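**Retrosynthetic overview**

1. The target is apigenin carrying on C8 the chain C1''H2–C2''H(isopropenyl)–C3''H2–C4''H2–C5''(Me)=CH2. The strategy rests on ring A being a phloroglucinol nucleus (oxygen on C5, C7 and C8a) fused to the γ-pyranone ring C, so that C5, C6, C7 and C8 can be grafted onto a finished ring C. It also rests on C8, C1'', C2'', C3'', C4'', C5'' being C2, C3, C4, C5, C6, C1 of ring-opened (R)-limonene.
2. After removal of the 4'-O-silyl group, ring A is cut at C7–C8 and C5–C6. This gives a 2-alkyl-3-ethoxycarbonyl-6-aryl-4-pyranone, whose lateral CH2 is the future C8 and whose ester carbon is the future C5, plus an acetyl donor (C6–C7).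
3. Ring C is cut at C4–C4a and O1–C2 (flavone numbering) into a limonene-derived β-keto ester and a 3-arylpropioloyl chloride made from 4-ethynylphenol (ring B).
4. The β-keto ester comes from limonene by epoxidation and periodate cleavage, one-carbon homologation of the aldehyde, methylenation of the ketone and a Roskamp reaction.
5. Ring order: ring B is bought, ring C is closed in step 10, ring A is closed in step 11.

Key step: step 11

Remark: the 4'-oxygen is carried as a triisopropylsilyl ether, because the lithium amide and alkoxide present in the ring A annulation would endanger a less hindered aryl silyl ether; fluoride still removes it at the end.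
Remark: the C6–C7 unit is delivered as 1-acetylimidazole, because the doubly stabilised lateral anion is too weak a nucleophile for an alkyl acetate and LiN(iPr)2 would enolise such an ester; the bonds formed are the same.

**Route**

Step 1
Reactants: 1 (R)-(+)-limonene
Product: 2 (4R)-1-methyl-4-(prop-1-en-2-yl)-7-oxabicyclo[4.1.0]heptane (limonene 1,2-oxide, cis/trans mixture)
Conditions: mCPBA (1.0 equiv), NaHCO3, CH2Cl2, 0 °C
Reagents that add atoms: 3-chloroperoxybenzoic acid (mCPBA), OOC(=O)c1cccc(Cl)c1
Why: Prilezhaev epoxidation, in which the peracid should prefer the more electron-rich trisubstituted ring alkene over the 1,1-disubstituted isopropenyl group; the two new epoxide centres need no control because step 2 destroys them, and C4 is untouched.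

Step 2
Reactants: 2 limonene 1,2-oxide
Product: 4 (3R)-6-oxo-3-(prop-1-en-2-yl)heptanal, via limonene-1,2-diol 3 (not isolated)
Conditions: H5IO6 (1.2 equiv), THF/H2O, 0 °C → rt
Reagents that add atoms: water, O
Why: Periodic acid opens the epoxide to the vicinal diol and then cleaves it (Malaprade glycol cleavage), so both epoxide diastereomers converge on one keto aldehyde whose stereocentre, β to the aldehyde, cannot epimerise.

Step 3
Reactants: 4 (3R)-6-oxo-3-(prop-1-en-2-yl)heptanal
Product: 5 (5R)-8-methoxy-5-(prop-1-en-2-yl)oct-7-en-2-one (E/Z mixture)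
Conditions: MeOCH2PPh3Cl (1.1 equiv), KN(SiMe3)2 (1.05 equiv), THF, 0 °C; then 4, −78 → −20 °C
Reagents that add atoms: (methoxymethyl)triphenylphosphonium chloride, COC[P+](c1ccccc1)(c1ccccc1)c1ccccc1.[Cl-]
Why: Wittig olefination with a non-stabilised alkoxymethylene ylide, which at low temperature should add to the aldehyde much faster than to the methyl ketone; the E/Z mixture does not matter because the enol ether is hydrolysed in step 5.

Step 4
Reactants: 5 (5R)-8-methoxy-5-(prop-1-en-2-yl)oct-7-en-2-one
Product: 6 (4R)-1-methoxy-7-methyl-4-(prop-1-en-2-yl)octa-1,7-diene (E/Z mixture)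
Conditions: MePPh3Br (2.0 equiv), KOtBu (1.9 equiv), THF, 0 °C → rt
Reagents that add atoms: methyltriphenylphosphonium bromide, C[P+](c1ccccc1)(c1ccccc1)c1ccccc1.[Br-]
Why: Wittig methylenation of an unhindered methyl ketone with Ph3P=CH2; the enol ether is inert to the basic conditions and the stereocentre is remote from the enolisable positions.

Step 5
Reactants: 6 (4R)-1-methoxy-7-methyl-4-(prop-1-en-2-yl)octa-1,7-diene
Product: 7 (4R)-7-methyl-4-(prop-1-en-2-yl)oct-7-enal
Conditions: 1 M aq. HCl, THF, 0 °C → rt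
Reagents that add atoms: water, O
Why: Acid-catalysed enol ether hydrolysis (protonation at carbon, hemiacetal, loss of methanol) completes the one-carbon homologation of the aldehyde; cold dilute acid is expected to leave the two 1,1-disubstituted alkenes unprotonated.

Step 6
Reactants: 7 (4R)-7-methyl-4-(prop-1-en-2-yl)oct-7-enal; 8 ethyl diazoacetate
Product: 9 ethyl (6R)-9-methyl-3-oxo-6-(prop-1-en-2-yl)dec-9-enoate
Conditions: SnCl2 (0.1 equiv), 8 (1.2 equiv), CH2Cl2, rt
Reagents that add atoms: none
Why: Roskamp reaction, in which the SnCl2-activated aldehyde is attacked by the diazo carbon and a 1,2-hydride shift with loss of N2 gives the β-keto ester; no metal carbene is formed, so the alkenes should not be cyclopropanated.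

Step 7
Reactants: 10 4-ethynylphenol
Product: 11 (4-ethynylphenoxy)tri(propan-2-yl)silane
Conditions: iPr3SiCl (1.1 equiv), imidazole (2.0 equiv), DMF, rt
Reagents that add atoms: chlorotri(propan-2-yl)silane, CC(C)[Si](Cl)(C(C)C)C(C)C
Why: Standard imidazole-mediated silylation of a phenol; the terminal alkyne does not react.

Step 8
Reactants: 11 (4-ethynylphenoxy)tri(propan-2-yl)silane
Product: 12 3-{4-[(triisopropylsilyl)oxy]phenyl}prop-2-ynoic acid
Conditions: n-BuLi (1.05 equiv), THF, −78 °C; CO2, −78 → 0 °C; cold 1 M HCl to pH 3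
Reagents that add atoms: carbon dioxide, O=C=O
Why: Deprotonation of the terminal alkyne and carboxylation of the lithium acetylide with CO2; the hindered aryl silyl ether should tolerate n-BuLi at −78 °C and the short cold acidification.

Step 9
Reactants: 12 3-{4-[(triisopropylsilyl)oxy]phenyl}prop-2-ynoic acid
Product: 13 3-{4-[(triisopropylsilyl)oxy]phenyl}prop-2-ynoyl chloride (used crude)
Conditions: (COCl)2 (1.5 equiv), DMF (cat.), CH2Cl2, 0 °C → rt; evaporate
Reagents that add atoms: oxalyl chloride, O=C(Cl)C(=O)Cl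
Why: Acid chloride formation through the catalytic Vilsmeier-type chloroiminium species at or below room temperature, which is mild enough to avoid addition of HCl across the alkyne.

Step 10
Reactants: 9 ethyl (6R)-9-methyl-3-oxo-6-(prop-1-en-2-yl)dec-9-enoate; 13 3-{4-[(triisopropylsilyl)oxy]phenyl}prop-2-ynoyl chloride
Product: 15 ethyl 2-[(3R)-6-methyl-3-(prop-1-en-2-yl)hept-6-en-1-yl]-4-oxo-6-{4-[(triisopropylsilyl)oxy]phenyl}-4H-pyran-3-carboxylate, via tricarbonyl alkynone 14 (not isolated)
Conditions: MgCl2 (1.1 equiv), pyridine (2.2 equiv), CH2Cl2, 0 °C; 13 (1.05 equiv), 0 °C → rt; then DMAP (0.2 equiv), 40 °C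
Reagents that add atoms: none
Why: C-Acylation of the magnesium chelate of the β-keto ester by the acid chloride (Rathke-type soft enolisation) and then 6-endo-dig oxa-Michael addition of the ketone enol oxygen to the alkynone, assisted by reversible β-addition of DMAP; the ketone oxygen is more nucleophilic than the ester oxygen, which places the ester on C3 next to the alkyl-bearing C2.

Step 11
Reactants: 15 ethyl 2-[(3R)-6-methyl-3-(prop-1-en-2-yl)hept-6-en-1-yl]-4-oxo-6-{4-[(triisopropylsilyl)oxy]phenyl}-4H-pyran-3-carboxylate; 16 1-acetylimidazole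
Product: 18 5,7-dihydroxy-8-[(2R)-5-methyl-2-(prop-1-en-2-yl)hex-5-en-1-yl]-2-{4-[(triisopropylsilyl)oxy]phenyl}-4H-chromen-4-one, via lateral methyl ketone 17 (not isolated)
Conditions: LiN(iPr)2 (1.05 equiv), THF, −78 °C; 16 (1.05 equiv), −78 → −40 °C; LiN(iPr)2 (2.5 equiv), −78 → 0 °C; aq. NH4Cl
Reagents that add atoms: none
Why: Proposed new method: LiN(iPr)2 removes a proton from the lateral CH2 on pyranone C2 (the future C8), whose anion is delocalised into the ring carbonyl and the C3 ester, and this chelated lithium enolate is C-acetylated by the acyl imidazole (C7–C8), the released imidazolide taking the now very acidic C8–H. The second charge of LiN(iPr)2 turns this monoanion into the 1,3-dicarbonyl-type dianion at the acetyl methyl (C6), which attacks the neighbouring ester carbonyl in a 6-(enolendo)-exo-trig Claisen (Dieckmann-type) closure (C5–C6), and loss of ethoxide with two enolisations aromatises ring A as the 5,7-diol. The closest known reaction types are the lateral lithiation and acylation of 2-alkyl-4-pyranones, the Claisen cyclisation of polycarbonyl dianions to resorcinols and phloroglucinols, and the annulation of ortho-toluate anions; running them in one flask on a 3-alkoxycarbonyl-4-pyranone is the untested part. No stereocentre is formed, and the C2'' centre, two carbons from C8 and not enolisable, is untouched. The step needs C- over O-acylation at the lateral carbon and C- over O-attack on the ester (O-attack would give a fused 2-pyranone lactone): the acyl imidazole on a lithium chelate, with imidazolide able to shuttle any enol ester back, favours the first, and forming the dianion at −78 °C before warming, so that the terminal carbanion is the most nucleophilic site, favours the second. The 8-alkyl rather than 6-alkyl pattern cannot scramble because O1–C8a already exists and the chain sits on the lateral carbon.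

Step 12
Reactants: 18 5,7-dihydroxy-8-[(2R)-5-methyl-2-(prop-1-en-2-yl)hex-5-en-1-yl]-2-{4-[(triisopropylsilyl)oxy]phenyl}-4H-chromen-4-one
Product: 19 5,7-dihydroxy-2-(4-hydroxyphenyl)-8-[(2R)-5-methyl-2-(prop-1-en-2-yl)hex-5-en-1-yl]-4H-chromen-4-one (CNP0187326.1)
Conditions: Bu4NF (3 equiv), THF, 0 °C; aq. NH4Cl
Reagents that add atoms: none
Why: Fluoride-driven cleavage of the aryl silicon–oxygen bond (strong Si–F bond, phenoxide leaving group); the acid-free conditions avoid cyclisation of the 7-hydroxyl onto the side-chain alkenes.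

**Compound list**

1 | (R)-(+)-limonene, (4R)-1-methyl-4-(prop-1-en-2-yl)cyclohex-1-ene | CC1=CC[C@@H](CC1)C(C)=C | starting material
2 | (4R)-1-methyl-4-(prop-1-en-2-yl)-7-oxabicyclo[4.1.0]heptane (cis/trans mixture) | CC12CC[C@H](CC1O2)C(C)=C | intermediate
3 | (4R)-1-methyl-4-(prop-1-en-2-yl)cyclohexane-1,2-diol (not isolated) | CC1(O)CC[C@H](CC1O)C(C)=C | intermediate
4 | (3R)-6-oxo-3-(prop-1-en-2-yl)heptanal | CC(=O)CC[C@H](CC=O)C(C)=C | intermediate
5 | (5R)-8-methoxy-5-(prop-1-en-2-yl)oct-7-en-2-one (E/Z) | CC(=O)CC[C@H](CC=COC)C(C)=C | intermediate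
6 | (4R)-1-methoxy-7-methyl-4-(prop-1-en-2-yl)octa-1,7-diene (E/Z) | C=C(C)CC[C@H](CC=COC)C(=C)C | intermediate
7 | (4R)-7-methyl-4-(prop-1-en-2-yl)oct-7-enal | C=C(C)CC[C@H](CCC=O)C(=C)C | intermediate
8 | ethyl diazoacetate | CCOC(=O)C=[N+]=[N-] | starting material
9 | ethyl (6R)-9-methyl-3-oxo-6-(prop-1-en-2-yl)dec-9-enoate | C=C(C)CC[C@H](CCC(=O)CC(=O)OCC)C(=C)C | intermediate
10 | 4-ethynylphenol | C#Cc1ccc(O)cc1 | starting material
11 | (4-ethynylphenoxy)tri(propan-2-yl)silane | C#Cc1ccc(O[Si](C(C)C)(C(C)C)C(C)C)cc1 | intermediate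
12 | 3-{4-[(triisopropylsilyl)oxy]phenyl}prop-2-ynoic acid | OC(=O)C#Cc1ccc(O[Si](C(C)C)(C(C)C)C(C)C)cc1 | intermediate
13 | 3-{4-[(triisopropylsilyl)oxy]phenyl}prop-2-ynoyl chloride | O=C(Cl)C#Cc1ccc(O[Si](C(C)C)(C(C)C)C(C)C)cc1 | intermediate
14 | ethyl (6R)-9-methyl-3-oxo-6-(prop-1-en-2-yl)-2-(3-{4-[(triisopropylsilyl)oxy]phenyl}prop-2-ynoyl)dec-9-enoate (enolised, not isolated) | C=C(C)CC[C@H](CCC(=O)C(C(=O)OCC)C(=O)C#Cc1ccc(O[Si](C(C)C)(C(C)C)C(C)C)cc1)C(=C)C | intermediate
15 | ethyl 2-[(3R)-6-methyl-3-(prop-1-en-2-yl)hept-6-en-1-yl]-4-oxo-6-{4-[(triisopropylsilyl)oxy]phenyl}-4H-pyran-3-carboxylate | C=C(C)CC[C@H](CCc1oc(-c2ccc(O[Si](C(C)C)(C(C)C)C(C)C)cc2)cc(=O)c1C(=O)OCC)C(=C)C | intermediate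
16 | 1-acetylimidazole | CC(=O)n1ccnc1 | starting material
17 | ethyl 2-[(5R)-8-methyl-2-oxo-5-(prop-1-en-2-yl)non-8-en-3-yl]-4-oxo-6-{4-[(triisopropylsilyl)oxy]phenyl}-4H-pyran-3-carboxylate (formed as its lithium enolate, not isolated) | C=C(C)CC[C@H](CC(C(C)=O)c1oc(-c2ccc(O[Si](C(C)C)(C(C)C)C(C)C)cc2)cc(=O)c1C(=O)OCC)C(=C)C | intermediate
18 | 5,7-dihydroxy-8-[(2R)-5-methyl-2-(prop-1-en-2-yl)hex-5-en-1-yl]-2-{4-[(triisopropylsilyl)oxy]phenyl}-4H-chromen-4-one | C=C(C)CC[C@H](Cc1c(O)cc(O)c2c(=O)cc(-c3ccc(O[Si](C(C)C)(C(C)C)C(C)C)cc3)oc12)C(=C)C | intermediate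
19 | 5,7-dihydroxy-2-(4-hydroxyphenyl)-8-[(2R)-5-methyl-2-(prop-1-en-2-yl)hex-5-en-1-yl]-4H-chromen-4-one | C=C(C)CC[C@H](Cc1c(O)cc(O)c2c(=O)cc(-c3ccc(O)cc3)oc12)C(=C)C | target

**Step count and risks**

Total step count: 12. Longest linear sequence: 9 steps (steps 1 to 6, then 10, 11 and 12); the arene branch (steps 7 to 9) joins at step 10.

Steps most likely to fail:

Step 11. The one-flask cascade may stall through O-acylation of the delocalised lateral anion, through lactonisation of the monoanion onto the ester before the dianion forms, or through incomplete second deprotonation. The fallback takes the cascade apart into known steps. It sets out from pyranone 15: deprotonation with LiN(SiMe3)2 at −78 °C and aldol addition of the lateral anion to acetaldehyde, quenched cold with AcOH to forestall lactonisation, would give ethyl 2-[(5R)-2-hydroxy-8-methyl-5-(prop-1-en-2-yl)non-8-en-3-yl]-4-oxo-6-{4-[(triisopropylsilyl)oxy]phenyl}-4H-pyran-3-carboxylate F1. Dess–Martin oxidation of F1 would give the methyl ketone 17, now isolated. A separate Dieckmann-type Claisen closure of this δ-keto ester (LiN(iPr)2, 2.2 equiv, THF, −78 → 0 °C) with aromatisation would return to the route at 18.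

Step 10. The alkynoyl chloride may be lost to conjugate addition of chloride or pyridine or to O-acylation, and the enol may close through the wrong position. The fallback builds ring C at the dihydro level and sets out from β-keto ester 9. Commercial (E)-4-hydroxycinnamic acid would be silylated on both oxygens (iPr3SiCl, imidazole, DMF) to triisopropylsilyl (2E)-3-{4-[(triisopropylsilyl)oxy]phenyl}prop-2-enoate F2. Selective cleavage of the silyl ester (K2CO3, MeOH/THF/H2O, 0 °C) would give (2E)-3-{4-[(triisopropylsilyl)oxy]phenyl}prop-2-enoic acid F3, and (COCl)2 with catalytic DMF would give (2E)-3-{4-[(triisopropylsilyl)oxy]phenyl}prop-2-enoyl chloride F4. C-Acylation of the magnesium enolate of 9 (MgCl2, pyridine) with F4 would give ethyl (6R)-9-methyl-3-oxo-6-(prop-1-en-2-yl)-2-[(2E)-3-{4-[(triisopropylsilyl)oxy]phenyl}prop-2-enoyl]dec-9-enoate F5. Its enol would close by 6-endo-trig oxa-Michael addition (DBU, cat.) to ethyl 6-[(3R)-6-methyl-3-(prop-1-en-2-yl)hept-6-en-1-yl]-4-oxo-2-{4-[(triisopropylsilyl)oxy]phenyl}-3,4-dihydro-2H-pyran-5-carboxylate F6. Dehydrogenation with DDQ (dioxane, 80 °C), as in the oxidation of flavanones to flavones, would return to the route at 15.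

Step 3. The ylide may fail to discriminate the aldehyde from the methyl ketone of 4, or the basic medium may trigger intramolecular aldol condensation of the keto aldehyde. The fallback masks the aldehyde first and sets out from 4. Chemoselective acetalisation (HC(OMe)3, CeCl3·7H2O (cat.), MeOH) would give (5R)-7,7-dimethoxy-5-(prop-1-en-2-yl)heptan-2-one F7. Wittig methylenation (MePPh3Br, KOtBu) would give (5R)-7,7-dimethoxy-2-methyl-5-(prop-1-en-2-yl)hept-1-ene F8. Mild acetal hydrolysis (aq. oxalic acid, THF) would give (3R)-6-methyl-3-(prop-1-en-2-yl)hept-6-enal F9. Wittig homologation of F9 with MeOCH2PPh3Cl and KN(SiMe3)2 would return to the route at 6.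

Further compounds
F1 | step 11 | ethyl 2-[(5R)-2-hydroxy-8-methyl-5-(prop-1-en-2-yl)non-8-en-3-yl]-4-oxo-6-{4-[(triisopropylsilyl)oxy]phenyl}-4H-pyran-3-carboxylate | C=C(C)CC[C@H](CC(C(C)O)c1oc(-c2ccc(O[Si](C(C)C)(C(C)C)C(C)C)cc2)cc(=O)c1C(=O)OCC)C(=C)C
F2 | step 10 | triisopropylsilyl (2E)-3-{4-[(triisopropylsilyl)oxy]phenyl}prop-2-enoate | CC(C)[Si](OC(=O)/C=C/c1ccc(O[Si](C(C)C)(C(C)C)C(C)C)cc1)(C(C)C)C(C)C
F3 | step 10 | (2E)-3-{4-[(triisopropylsilyl)oxy]phenyl}prop-2-enoic acid | OC(=O)/C=C/c1ccc(O[Si](C(C)C)(C(C)C)C(C)C)cc1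
F4 | step 10 | (2E)-3-{4-[(triisopropylsilyl)oxy]phenyl}prop-2-enoyl chloride | O=C(Cl)/C=C/c1ccc(O[Si](C(C)C)(C(C)C)C(C)C)cc1
F5 | step 10 | ethyl (6R)-9-methyl-3-oxo-6-(prop-1-en-2-yl)-2-[(2E)-3-{4-[(triisopropylsilyl)oxy]phenyl}prop-2-enoyl]dec-9-enoate | C=C(C)CC[C@H](CCC(=O)C(C(=O)OCC)C(=O)/C=C/c1ccc(O[Si](C(C)C)(C(C)C)C(C)C)cc1)C(=C)C
F6 | step 10 | ethyl 6-[(3R)-6-methyl-3-(prop-1-en-2-yl)hept-6-en-1-yl]-4-oxo-2-{4-[(triisopropylsilyl)oxy]phenyl}-3,4-dihydro-2H-pyran-5-carboxylate (C2 epimers) | C=C(C)CC[C@H](CCC1=C(C(=O)OCC)C(=O)CC(c2ccc(O[Si](C(C)C)(C(C)C)C(C)C)cc2)O1)C(=C)C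
F7 | step 3 | (5R)-7,7-dimethoxy-5-(prop-1-en-2-yl)heptan-2-one | CC(=O)CC[C@H](CC(OC)OC)C(C)=C
F8 | step 3 | (5R)-7,7-dimethoxy-2-methyl-5-(prop-1-en-2-yl)hept-1-ene | C=C(C)CC[C@H](CC(OC)OC)C(=C)C
F9 | step 3 | (3R)-6-methyl-3-(prop-1-en-2-yl)hept-6-enal | C=C(C)CC[C@H](CC=O)C(=C)C
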